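**Plan**
- Each half is numbered C1 (ester C=O) to C9 (carbinol CH carrying the oxazol-5-ylmethyl group). The 20-membered diolide ring holds one cis-disubstituted C4=C5 alkene per half, and each can be stored as a conjugated C4≡C5 alkyne, so the ring is opened retrosynthetically at C4≡C5 of one half (ring-closing alkyne metathesis).
- The linear diyne is then cut at both C1–O ester bonds and both C3–C4 bonds. This leaves two C5–C9 alkynols that differ only at the alkyne terminus (methyl-capped or terminal), (Z)-3-iodo-2-methylacrylic acid (used twice) and propyne.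
- Forward: syn aldol, C7 iodide, propargylic alkylation, oxazole formation; then ester, Sonogashira, enyne semi-reduction (first Z,Z-dienoate), ester, Sonogashira with propyne. The only ring closure is the metathesis; a last cis semi-reduction gives the target.
- Stereochemistry: C8 and C9 of both halves come from one auxiliary-controlled syn aldol; both 2Z alkenes from anti-carbomagnesiation/iodination of propargyl alcohol; both 4Z alkenes from cis semi-reduction of alkynes.

Key step: step 23

Assumption: 3-(4-methoxybenzyloxy)propanal is treated as a purchasable aldehyde.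

**Step 1**
Reactants: 1 (S)-4-benzyl-3-propionyloxazolidin-2-one; 2 3-(4-methoxybenzyloxy)propanal
Product: 4 (4S)-4-benzyl-3-[(2S,3R)-3-hydroxy-5-(4-methoxybenzyloxy)-2-methylpentanoyl]oxazolidin-2-one, via Z-boron enolate 3 (not isolated)
Conditions: Bu2BOTf, i-Pr2NEt, CH2Cl2, −78 → 0 °C; then 2, −78 → 0 °C; pH 7 buffer, MeOH, H2O2, 0 °C
Reagents that add atoms: none
Why: Evans syn aldol, in which the Z-boron enolate 3 reacts through a chair Zimmerman–Traxler transition state on the face away from the benzyl group, so that C8 (methyl) and C9 (hydroxyl) should be set syn in the absolute sense that becomes (8R,9R) in the target.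

**Step 2**
Reactants: 4 aldol adduct
Product: 5 (4S)-4-benzyl-3-[(2S,3R)-3-(tert-butyldimethylsilyloxy)-5-(4-methoxybenzyloxy)-2-methylpentanoyl]oxazolidin-2-one
Conditions: TBSOTf, 2,6-lutidine, CH2Cl2, 0 °C
Reagents that add atoms: tert-butyldimethylsilyl triflate, CC(C)(C)[Si](C)(C)OS(=O)(=O)C(F)(F)F
Why: Silylation of a secondary alcohol with a silyl triflate and a hindered base is routine and blocks retro-aldol cleavage in the following steps.

**Step 3**
Reactants: 5 silyl ether imide
Product: 6 (2R,3R)-3-(tert-butyldimethylsilyloxy)-5-(4-methoxybenzyloxy)-2-methylpentan-1-ol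
Conditions: LiBH4, MeOH (1 equiv), THF, 0 °C
Reagents that add atoms: none
Why: Reductive cleavage of the N-acyloxazolidinone by borohydride attack at the exocyclic carbonyl should give the primary alcohol (C7) without touching the adjacent C8 stereocentre.

**Step 4**
Reactants: 6 primary alcohol
Product: 7 tert-butyl{[(3R,4S)-5-iodo-1-(4-methoxybenzyloxy)-4-methylpentan-3-yl]oxy}dimethylsilane
Conditions: I2, PPh3, imidazole, CH2Cl2, 0 °C → rt
Reagents that add atoms: iodine, II
Why: Appel-type iodination converts the primary alcohol into the iodide by SN2 at the CH2 carbon, which is not a stereocentre.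

**Step 5**
Reactants: 7 C7 iodide; 8 2-butyne
Product: 10 tert-butyl{[(3R,4R)-1-(4-methoxybenzyloxy)-4-methylnon-7-yn-3-yl]oxy}dimethylsilane, via but-2-ynyllithium 9 (not isolated)
Conditions: 8 (excess), n-BuLi, TMEDA, THF, −78 → 0 °C; then 7, THF, −78 °C → rt
Reagents that add atoms: none
Why: Propargylic lithiation of 2-butyne gives 9, which should alkylate the primary iodide by SN2 mainly through its CH2 terminus (alkylation of a propargyl/allenyl lithium reagent), adding C6 and the methyl-capped C5 alkyne in one operation.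

**Step 6**
Reactants: 10 PMB ether
Product: 11 (3R,4R)-3-(tert-butyldimethylsilyloxy)-4-methylnon-7-yn-1-ol
Conditions: DDQ, CH2Cl2/pH 7 buffer, 0 °C
Reagents that add atoms: none
Why: Oxidative cleavage of the 4-methoxybenzyl ether by DDQ proceeds through the benzylic oxocarbenium ion and leaves the silyl ether and the alkyne alone.

**Step 7**
Reactants: 11 primary alcohol
Product: 12 (3R,4R)-3-(tert-butyldimethylsilyloxy)-4-methylnon-7-ynal
Conditions: Dess–Martin periodinane, CH2Cl2, rt
Reagents that add atoms: none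
Why: Dess–Martin oxidation stops at the aldehyde under nearly neutral conditions, so the β-silyloxy aldehyde should not eliminate.

**Step 8**
Reactants: 12 aldehyde; 13 TosMIC
Product: 15 5-[(2R,3R)-2-(tert-butyldimethylsilyloxy)-3-methyloct-6-yn-1-yl]oxazole, via 4-tosyloxazoline 14 (not isolated)
Conditions: K2CO3, MeOH, rt → 65 °C
Reagents that add atoms: none
Why: van Leusen oxazole synthesis, in which deprotonated TosMIC adds to the aldehyde, the alkoxide closes onto the isocyanide carbon to give oxazoline 14, and loss of p-toluenesulfinate aromatises it to the 5-substituted oxazole.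

**Step 9**
Reactants: 15 silyl ether
Product: 16 (2R,3R)-3-methyl-1-(oxazol-5-yl)oct-6-yn-2-ol
Conditions: Bu4NF, THF, 0 °C → rt
Reagents that add atoms: none
Why: Fluoride-mediated desilylation frees the C9 hydroxyl; the oxazole and the internal alkyne are stable to Bu4NF.

**Step 10**
Reactants: 7 C7 iodide; 17 1-(trimethylsilyl)propyne
Product: 19 tert-butyl{[(3R,4R)-1-(4-methoxybenzyloxy)-4-methyl-8-(trimethylsilyl)oct-7-yn-3-yl]oxy}dimethylsilane, via 3-(trimethylsilyl)prop-2-ynyllithium 18 (not isolated)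
Conditions: 17, n-BuLi, THF, −78 → −20 °C; then 7, −78 °C → rt
Reagents that add atoms: none
Why: Alkylation of the lithiated silylpropyne 18 should occur at the propargylic carbon, because the silyl group shields the alkyne terminus, and gives the C5 alkyne in masked terminal form.

**Step 11**
Reactants: 19 PMB ether
Product: 20 (3R,4R)-3-(tert-butyldimethylsilyloxy)-4-methyl-8-(trimethylsilyl)oct-7-yn-1-ol
Conditions: DDQ, CH2Cl2/pH 7 buffer, 0 °C
Reagents that add atoms: none
Why: Oxidative PMB ether cleavage with DDQ, as in step 6; the alkynylsilane is inert to the quinone.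

**Step 12**
Reactants: 20 primary alcohol
Product: 21 (3R,4R)-3-(tert-butyldimethylsilyloxy)-4-methyl-8-(trimethylsilyl)oct-7-ynal
Conditions: Dess–Martin periodinane, CH2Cl2, rt
Reagents that add atoms: none
Why: Dess–Martin oxidation to the aldehyde under nearly neutral conditions, as in step 7.

**Step 13**
Reactants: 21 aldehyde; 13 TosMIC
Product: 23 5-[(2R,3R)-2-(tert-butyldimethylsilyloxy)-3-methylhept-6-yn-1-yl]oxazole, via silylalkyne 4-tosyloxazoline 22 (not isolated)
Conditions: K2CO3, MeOH, rt → 65 °C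
Reagents that add atoms: none
Why: van Leusen oxazole synthesis as in step 8; the same carbonate/methanol medium cleaves the alkynyl C–Si bond, so the terminal alkyne needed for cross-coupling should be released in the same flask.

**Step 14**
Reactants: 24 propargyl alcohol
Product: 26 (Z)-3-iodo-2-methylprop-2-en-1-ol, via alkenylmagnesium alkoxide 25 (not isolated)
Conditions: MeMgBr, CuI (10 mol%), THF, −10 °C → rt; then I2, −10 → 0 °C
Reagents that add atoms: methylmagnesium bromide, C[Mg]Br; iodine, II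
Why: Copper-catalysed anti-carbomagnesiation of the propargylic alkoxide delivers methyl to C2 and leaves the C3–Mg bond cis to CH2O in the chelate 25, and iodinolysis with retention should give the Z-iodide.

**Step 15**
Reactants: 26 allylic alcohol
Product: 27 (Z)-3-iodo-2-methylprop-2-enal
Conditions: MnO2, CH2Cl2, rt, dark
Reagents that add atoms: none
Why: MnO2 oxidises allylic alcohols selectively to enals under neutral conditions, which should preserve the Z geometry when light and acid are excluded.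

**Step 16**
Reactants: 27 enal
Product: 28 (Z)-3-iodo-2-methylprop-2-enoic acid
Conditions: NaClO2, NaH2PO4, 2-methyl-2-butene, t-BuOH/H2O, 0 °C → rt
Reagents that add atoms: sodium chlorite, [Na+].[O-]Cl=O
Why: Pinnick oxidation converts enals into acids without isomerising or attacking the alkene, the added alkene scavenging hypochlorous acid.

**Step 17**
Reactants: 16 alkynol; 28 iodoacrylic acid
Product: 30 (2R,3R)-3-methyl-1-(oxazol-5-yl)oct-6-yn-2-yl (Z)-3-iodo-2-methylprop-2-enoate, via Yamaguchi mixed anhydride 29 (not isolated)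
Conditions: 28, 2,4,6-Cl3C6H2COCl, Et3N, toluene, rt; then 16, DMAP, toluene, 0 °C → rt
Reagents that add atoms: none
Why: Yamaguchi esterification, in which DMAP opens the mixed anhydride 29 at the less hindered acryloyl carbonyl and the acylpyridinium acylates the hindered C9 alcohol with retention at carbon.

**Step 18**
Reactants: 30 iodoacrylate; 23 terminal alkyne
Product: 31 (2R,3R)-3-methyl-1-(oxazol-5-yl)oct-6-yn-2-yl (2Z,8R,9R)-9-(tert-butyldimethylsilyloxy)-2,8-dimethyl-10-(oxazol-5-yl)dec-2-en-4-ynoate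
Conditions: Pd(PPh3)2Cl2 (5 mol%), CuI (10 mol%), Et3N, THF, rt
Reagents that add atoms: none
Why: Sonogashira coupling of a Z-β-iodoacrylate with a terminal alkyne forms C3–C4 of the second half with retention of the alkene geometry; the methyl-capped internal alkyne cannot enter the copper acetylide cycle.

**Step 19**
Reactants: 31 enyne ester
Product: 32 (2R,3R)-3-methyl-1-(oxazol-5-yl)oct-6-yn-2-yl (2Z,4Z,8R,9R)-9-(tert-butyldimethylsilyloxy)-2,8-dimethyl-10-(oxazol-5-yl)deca-2,4-dienoate
Conditions: Zn dust activated with Cu(OAc)2 and AgNO3 (pre-formed couple), MeOH/H2O/THF, 45 °C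
Reagents that add atoms: none
Why: Activated-zinc semi-reduction transfers two hydrogens cis only to alkynes activated by conjugation, so the enyne should become the (2Z,4Z)-dienoate while the isolated methyl-capped alkyne is kept for ring closure.

**Step 20**
Reactants: 32 silyl ether
Product: 33 (2R,3R)-3-methyl-1-(oxazol-5-yl)oct-6-yn-2-yl (2Z,4Z,8R,9R)-9-hydroxy-2,8-dimethyl-10-(oxazol-5-yl)deca-2,4-dienoate
Conditions: HF·pyridine, pyridine, THF, 0 °C → rt
Reagents that add atoms: none
Why: Buffered acidic fluoride desilylation removes the secondary silyl ether without base that could isomerise the Z,Z-dienoate or cleave the ester.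

**Step 21**
Reactants: 33 alcohol; 28 iodoacrylic acid
Product: 35 (2R,3R)-3-methyl-1-(oxazol-5-yl)oct-6-yn-2-yl (2Z,4Z,8R,9R)-9-{[(Z)-3-iodo-2-methylprop-2-enoyl]oxy}-2,8-dimethyl-10-(oxazol-5-yl)deca-2,4-dienoate, via Shiina mixed anhydride 34 (not isolated)
Conditions: 28, 2-methyl-6-nitrobenzoic anhydride (MNBA), DMAP, Et3N, CH2Cl2, rt
Reagents that add atoms: none
Why: Shiina esterification, in which MNBA converts the acid in situ into the mixed anhydride 34, DMAP attacks its less hindered acryloyl carbonyl and the acylpyridinium acylates the C9 alcohol with retention; the one-pot, room-temperature conditions suit the Z,Z-dienoate, whose existing ester is not an activated acyl group.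

**Step 22**
Reactants: 35 iodoacrylate; 36 propyne
Product: 37 (2R,3R)-3-methyl-1-(oxazol-5-yl)oct-6-yn-2-yl (2Z,4Z,8R,9R)-2,8-dimethyl-9-{[(Z)-2-methylhex-2-en-4-ynoyl]oxy}-10-(oxazol-5-yl)deca-2,4-dienoate
Conditions: propyne (excess), Pd(PPh3)2Cl2 (5 mol%), CuI (10 mol%), Et3N, THF, −20 °C → rt
Reagents that add atoms: none
Why: Sonogashira coupling with propyne installs the methyl-capped enyne with retention of the 2Z geometry; the internal alkyne and the dienoate are spectators.

**Step 23**
Reactants: 37 linear diester diyne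
Product: 38 (3Z,9R,10R,13Z,15Z,19R,20R)-3,9,13,19-tetramethyl-10,20-bis(oxazol-5-ylmethyl)-1,11-dioxacycloicosa-3,13,15-trien-5-yne-2,12-dione
Conditions: Mo(≡CC6H4OMe-4)(OSiPh3)3 (20 mol%), 5 Å molecular sieves, toluene (0.002 M), rt → 60 °C
Reagents that add atoms: none
Why: Ring-closing alkyne metathesis: the molybdenum alkylidyne adds to one capped alkyne by [2+2] cycloaddition to a molybdenacyclobutadiene, cycloreverts to a substrate-bound alkylidyne, and repeats the sequence intramolecularly on the second alkyne. The closest known reaction type is macrocyclic ring-closing alkyne metathesis of a 1,3-enyne with an alkyl-capped alkyne using triarylsilanolate molybdenum alkylidynes. The one ring formed is the 20-membered diolide, closed by forming C4≡C5 with both alkyne carbons inside the ring and both methyl caps expelled as 2-butyne, which the sieves absorb so that the equilibrium is drawn to the unstrained cycloalkyne. No stereocentre is created, and C8/C9 of both halves and the three existing Z-alkenes stay untouched because the alkylidyne does not react with C=C bonds. The step needs ring closure to outrun acyclic diyne metathesis and a catalyst that survives two esters and two oxazole nitrogens: the substrate offers exactly two metathesis-active groups, both methyl-capped, high dilution and butyne removal favour cyclisation, and the bulky silanolate shell keeps the weakly basic azoles off the metal.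

**Step 24**
Reactants: 38 macrocyclic enyne
Product: 39 (3Z,5Z,9R,10R,13Z,15Z,19R,20R)-3,9,13,19-tetramethyl-10,20-bis(oxazol-5-ylmethyl)-1,11-dioxacycloicosa-3,5,13,15-tetraene-2,12-dione (CNP0414419.1)
Conditions: Zn dust activated with Cu(OAc)2 and AgNO3 (pre-formed couple), MeOH/H2O/THF, 45 °C
Reagents that add atoms: none
Why: Activated-zinc semi-reduction delivers two hydrogens syn to the conjugated ring alkyne and should give the last 4Z alkene, while the ester-conjugated alkenes, the finished diene and the oxazoles are not reduced.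

**Compound list**
1 | (S)-4-benzyl-3-propionyloxazolidin-2-one | CCC(=O)N1[C@@H](Cc2ccccc2)COC1=O | starting material
2 | 3-(4-methoxybenzyloxy)propanal | O=CCCOCc1ccc(OC)cc1 | starting material
3 | (S)-4-benzyl-3-[(Z)-1-(dibutylboryloxy)prop-1-enyl]oxazolidin-2-one (Z-boron enolate) | C/C=C(\OB(CCCC)CCCC)N1[C@@H](Cc2ccccc2)COC1=O | intermediate
4 | (4S)-4-benzyl-3-[(2S,3R)-3-hydroxy-5-(4-methoxybenzyloxy)-2-methylpentanoyl]oxazolidin-2-one | O=C([C@@H](C)[C@@H](CCOCc1ccc(OC)cc1)O)N1[C@@H](Cc2ccccc2)COC1=O | intermediate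
5 | (4S)-4-benzyl-3-[(2S,3R)-3-(tert-butyldimethylsilyloxy)-5-(4-methoxybenzyloxy)-2-methylpentanoyl]oxazolidin-2-one | O=C([C@@H](C)[C@@H](CCOCc1ccc(OC)cc1)O[Si](C)(C)C(C)(C)C)N1[C@@H](Cc2ccccc2)COC1=O | intermediate
6 | (2R,3R)-3-(tert-butyldimethylsilyloxy)-5-(4-methoxybenzyloxy)-2-methylpentan-1-ol | OC[C@@H](C)[C@@H](CCOCc1ccc(OC)cc1)O[Si](C)(C)C(C)(C)C | intermediate
7 | tert-butyl{[(3R,4S)-5-iodo-1-(4-methoxybenzyloxy)-4-methylpentan-3-yl]oxy}dimethylsilane | IC[C@@H](C)[C@@H](CCOCc1ccc(OC)cc1)O[Si](C)(C)C(C)(C)C | intermediate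
8 | 2-butyne | CC#CC | starting material
9 | but-2-yn-1-yllithium | [Li]CC#CC | intermediate
10 | tert-butyl{[(3R,4R)-1-(4-methoxybenzyloxy)-4-methylnon-7-yn-3-yl]oxy}dimethylsilane | CC#CCC[C@@H](C)[C@@H](CCOCc1ccc(OC)cc1)O[Si](C)(C)C(C)(C)C | intermediate
11 | (3R,4R)-3-(tert-butyldimethylsilyloxy)-4-methylnon-7-yn-1-ol | CC#CCC[C@@H](C)[C@@H](CCO)O[Si](C)(C)C(C)(C)C | intermediate
12 | (3R,4R)-3-(tert-butyldimethylsilyloxy)-4-methylnon-7-ynal | CC#CCC[C@@H](C)[C@@H](CC=O)O[Si](C)(C)C(C)(C)C | intermediate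
13 | TosMIC (p-toluenesulfonylmethyl isocyanide) | [C-]#[N+]CS(=O)(=O)c1ccc(C)cc1 | starting material
14 | 5-[(2R,3R)-2-(tert-butyldimethylsilyloxy)-3-methyloct-6-yn-1-yl]-4-tosyl-4,5-dihydrooxazole (ring C4/C5 configuration not fixed) | CC#CCC[C@@H](C)[C@@H](CC1OC=NC1S(=O)(=O)c1ccc(C)cc1)O[Si](C)(C)C(C)(C)C | intermediate
15 | 5-[(2R,3R)-2-(tert-butyldimethylsilyloxy)-3-methyloct-6-yn-1-yl]oxazole | CC#CCC[C@@H](C)[C@@H](Cc1cnco1)O[Si](C)(C)C(C)(C)C | intermediate
16 | (2R,3R)-3-methyl-1-(oxazol-5-yl)oct-6-yn-2-ol | CC#CCC[C@@H](C)[C@@H](Cc1cnco1)O | intermediate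
17 | 1-(trimethylsilyl)propyne | CC#C[Si](C)(C)C | starting material
18 | 3-(trimethylsilyl)prop-2-yn-1-yllithium | [Li]CC#C[Si](C)(C)C | intermediate
19 | tert-butyl{[(3R,4R)-1-(4-methoxybenzyloxy)-4-methyl-8-(trimethylsilyl)oct-7-yn-3-yl]oxy}dimethylsilane | C[Si](C)(C)C#CCC[C@@H](C)[C@@H](CCOCc1ccc(OC)cc1)O[Si](C)(C)C(C)(C)C | intermediate
20 | (3R,4R)-3-(tert-butyldimethylsilyloxy)-4-methyl-8-(trimethylsilyl)oct-7-yn-1-ol | C[Si](C)(C)C#CCC[C@@H](C)[C@@H](CCO)O[Si](C)(C)C(C)(C)C | intermediate
21 | (3R,4R)-3-(tert-butyldimethylsilyloxy)-4-methyl-8-(trimethylsilyl)oct-7-ynal | C[Si](C)(C)C#CCC[C@@H](C)[C@@H](CC=O)O[Si](C)(C)C(C)(C)C | intermediate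
22 | 5-[(2R,3R)-2-(tert-butyldimethylsilyloxy)-3-methyl-7-(trimethylsilyl)hept-6-yn-1-yl]-4-tosyl-4,5-dihydrooxazole (ring C4/C5 configuration not fixed) | C[Si](C)(C)C#CCC[C@@H](C)[C@@H](CC1OC=NC1S(=O)(=O)c1ccc(C)cc1)O[Si](C)(C)C(C)(C)C | intermediate
23 | 5-[(2R,3R)-2-(tert-butyldimethylsilyloxy)-3-methylhept-6-yn-1-yl]oxazole | C#CCC[C@@H](C)[C@@H](Cc1cnco1)O[Si](C)(C)C(C)(C)C | intermediate
24 | propargyl alcohol | C#CCO | starting material
25 | bromomagnesium (Z)-3-(bromomagnesio)-2-methylprop-2-en-1-olate | Br[Mg]OC/C(C)=C\[Mg]Br | intermediate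
26 | (Z)-3-iodo-2-methylprop-2-en-1-ol | OC/C(C)=C\I | intermediate
27 | (Z)-3-iodo-2-methylprop-2-enal | O=C/C(C)=C\I | intermediate
28 | (Z)-3-iodo-2-methylprop-2-enoic acid | OC(=O)/C(C)=C\I | intermediate
29 | (Z)-3-iodo-2-methylprop-2-enoic 2,4,6-trichlorobenzoic anhydride | O=C(OC(=O)/C(C)=C\I)c1c(Cl)cc(Cl)cc1Cl | intermediate
30 | (2R,3R)-3-methyl-1-(oxazol-5-yl)oct-6-yn-2-yl (Z)-3-iodo-2-methylprop-2-enoate | CC#CCC[C@@H](C)[C@@H](Cc1cnco1)OC(=O)/C(C)=C\I | intermediate
31 | (2R,3R)-3-methyl-1-(oxazol-5-yl)oct-6-yn-2-yl (2Z,8R,9R)-9-(tert-butyldimethylsilyloxy)-2,8-dimethyl-10-(oxazol-5-yl)dec-2-en-4-ynoate | CC#CCC[C@@H](C)[C@@H](Cc1cnco1)OC(=O)/C(C)=C\C#CCC[C@@H](C)[C@@H](Cc1cnco1)O[Si](C)(C)C(C)(C)C | intermediate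
32 | (2R,3R)-3-methyl-1-(oxazol-5-yl)oct-6-yn-2-yl (2Z,4Z,8R,9R)-9-(tert-butyldimethylsilyloxy)-2,8-dimethyl-10-(oxazol-5-yl)deca-2,4-dienoate | CC#CCC[C@@H](C)[C@@H](Cc1cnco1)OC(=O)/C(C)=C\C=C/CC[C@@H](C)[C@@H](Cc1cnco1)O[Si](C)(C)C(C)(C)C | intermediate
33 | (2R,3R)-3-methyl-1-(oxazol-5-yl)oct-6-yn-2-yl (2Z,4Z,8R,9R)-9-hydroxy-2,8-dimethyl-10-(oxazol-5-yl)deca-2,4-dienoate | CC#CCC[C@@H](C)[C@@H](Cc1cnco1)OC(=O)/C(C)=C\C=C/CC[C@@H](C)[C@@H](Cc1cnco1)O | intermediate
34 | (Z)-3-iodo-2-methylprop-2-enoic 2-methyl-6-nitrobenzoic anhydride | O=C(OC(=O)/C(C)=C\I)c1c(C)cccc1[N+](=O)[O-] | intermediate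
35 | (2R,3R)-3-methyl-1-(oxazol-5-yl)oct-6-yn-2-yl (2Z,4Z,8R,9R)-9-{[(Z)-3-iodo-2-methylprop-2-enoyl]oxy}-2,8-dimethyl-10-(oxazol-5-yl)deca-2,4-dienoate | CC#CCC[C@@H](C)[C@@H](Cc1cnco1)OC(=O)/C(C)=C\C=C/CC[C@@H](C)[C@@H](Cc1cnco1)OC(=O)/C(C)=C\I | intermediate
36 | propyne | CC#C | starting material
37 | (2R,3R)-3-methyl-1-(oxazol-5-yl)oct-6-yn-2-yl (2Z,4Z,8R,9R)-2,8-dimethyl-9-{[(Z)-2-methylhex-2-en-4-ynoyl]oxy}-10-(oxazol-5-yl)deca-2,4-dienoate | CC#CCC[C@@H](C)[C@@H](Cc1cnco1)OC(=O)/C(C)=C\C=C/CC[C@@H](C)[C@@H](Cc1cnco1)OC(=O)/C(C)=C\C#CC | intermediate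
38 | (3Z,9R,10R,13Z,15Z,19R,20R)-3,9,13,19-tetramethyl-10,20-bis(oxazol-5-ylmethyl)-1,11-dioxacycloicosa-3,13,15-trien-5-yne-2,12-dione | C/C1=C/C#CCC[C@@H](C)[C@@H](Cc2cnco2)OC(=O)/C(C)=C\C=C/CC[C@@H](C)[C@@H](Cc2cnco2)OC1=O | intermediate
39 | (3Z,5Z,9R,10R,13Z,15Z,19R,20R)-3,9,13,19-tetramethyl-10,20-bis(oxazol-5-ylmethyl)-1,11-dioxacycloicosa-3,5,13,15-tetraene-2,12-dione (CNP0414419.1) | C/C1=C/C=C\CC[C@@H](C)[C@@H](Cc2cnco2)OC(=O)/C(C)=C\C=C/CC[C@@H](C)[C@@H](Cc2cnco2)OC1=O | target

**Step count**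
Total: 24 steps. Longest linear sequence: 17 steps (steps 1–9, then 17–24). Alkyne 23 joins after 8 steps (1–4, 10–13) and acid 28 after 3 (14–16).

**Steps most likely to fail**

1. Step 23. Coordination of the two oxazole nitrogens to molybdenum may slow turnover until intermolecular metathesis (oligomerisation) and catalyst decay win over ring closure. The fallback closes the ring by ester formation instead and sets out from 23 and 28. Acid 28 would be esterified with 2-(trimethylsilyl)ethanol (DCC, DMAP) to 2-(trimethylsilyl)ethyl (Z)-3-iodo-2-methylprop-2-enoate F1. Sonogashira coupling of F1 with 23 should give 2-(trimethylsilyl)ethyl (2Z,8R,9R)-9-(tert-butyldimethylsilyloxy)-2,8-dimethyl-10-(oxazol-5-yl)dec-2-en-4-ynoate F2. Semi-reduction with the activated zinc couple would give 2-(trimethylsilyl)ethyl (2Z,4Z,8R,9R)-9-(tert-butyldimethylsilyloxy)-2,8-dimethyl-10-(oxazol-5-yl)deca-2,4-dienoate F3. Bu4NF would remove both silyl groups to give (2Z,4Z,8R,9R)-9-hydroxy-2,8-dimethyl-10-(oxazol-5-yl)deca-2,4-dienoic acid F4. Head-to-tail Yamaguchi cyclodimerisation of F4 under high dilution, helped by the strain of the 10-membered monolide, comes back to the route at 39.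

2. Step 8 (the same reaction recurs in step 13). Base-induced β-elimination of the silanol from the β-silyloxy aldehyde in carbonate/methanol may compete with TosMIC addition. The fallback builds the oxazole from an ester and sets out from 12. Pinnick oxidation would give (3R,4R)-3-(tert-butyldimethylsilyloxy)-4-methylnon-7-ynoic acid F5, and trimethylsilyldiazomethane in MeOH/toluene its methyl ester, methyl (3R,4R)-3-(tert-butyldimethylsilyloxy)-4-methylnon-7-ynoate F6. Lithiomethyl isocyanide F7 (2 equiv, from methyl isocyanide and n-BuLi in THF at −78 °C) would acylate on F6 to (4R,5R)-4-(tert-butyldimethylsilyloxy)-1-isocyano-5-methyldec-8-yn-2-one F8. F8 is held as its enolate and closes to the oxazole on quench (Schöllkopf oxazole synthesis), coming back to the route at 15.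

3. Step 5. The ambident butynyl anion may attack through its allenyl terminus, and SN2 at the β-branched iodide may be slow enough for E2 to compete. The fallback sets out from 19, which step 10 already supplies. MeLi·LiBr in THF would cleave the C–Si bond to the lithium acetylide, lithium (5R,6R)-6-(tert-butyldimethylsilyloxy)-8-(4-methoxybenzyloxy)-5-methyloct-1-yn-1-ide F9, which is methylated in the same flask with MeI and comes back to the route at 10.

**Further compounds**
F1 | step 23 | 2-(trimethylsilyl)ethyl (Z)-3-iodo-2-methylprop-2-enoate | C[Si](C)(C)CCOC(=O)/C(C)=C\I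
F2 | step 23 | 2-(trimethylsilyl)ethyl (2Z,8R,9R)-9-(tert-butyldimethylsilyloxy)-2,8-dimethyl-10-(oxazol-5-yl)dec-2-en-4-ynoate | C[Si](C)(C)CCOC(=O)/C(C)=C\C#CCC[C@@H](C)[C@@H](Cc1cnco1)O[Si](C)(C)C(C)(C)C
F3 | step 23 | 2-(trimethylsilyl)ethyl (2Z,4Z,8R,9R)-9-(tert-butyldimethylsilyloxy)-2,8-dimethyl-10-(oxazol-5-yl)deca-2,4-dienoate | C[Si](C)(C)CCOC(=O)/C(C)=C\C=C/CC[C@@H](C)[C@@H](Cc1cnco1)O[Si](C)(C)C(C)(C)C
F4 | step 23 | (2Z,4Z,8R,9R)-9-hydroxy-2,8-dimethyl-10-(oxazol-5-yl)deca-2,4-dienoic acid | OC(=O)/C(C)=C\C=C/CC[C@@H](C)[C@@H](Cc1cnco1)O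
F5 | step 8 | (3R,4R)-3-(tert-butyldimethylsilyloxy)-4-methylnon-7-ynoic acid | CC#CCC[C@@H](C)[C@@H](CC(=O)O)O[Si](C)(C)C(C)(C)C
F6 | step 8 | methyl (3R,4R)-3-(tert-butyldimethylsilyloxy)-4-methylnon-7-ynoate | CC#CCC[C@@H](C)[C@@H](CC(=O)OC)O[Si](C)(C)C(C)(C)C
F7 | step 8 | lithiomethyl isocyanide | [Li]C[N+]#[C-]
F8 | step 8 | (4R,5R)-4-(tert-butyldimethylsilyloxy)-1-isocyano-5-methyldec-8-yn-2-one | CC#CCC[C@@H](C)[C@@H](CC(=O)C[N+]#[C-])O[Si](C)(C)C(C)(C)C
F9 | step 5 | lithium (5R,6R)-6-(tert-butyldimethylsilyloxy)-8-(4-methoxybenzyloxy)-5-methyloct-1-yn-1-ide | [Li]C#CCC[C@@H](C)[C@@H](CCOCc1ccc(OC)cc1)O[Si](C)(C)C(C)(C)C
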